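**Retrosynthetic overview**

1. The plan rests on the C3a–C7a fusion bond of the 2,3-dihydrobenzofuran: the arene carbons C5 (acetyl), C6 (oxygen) and C7a (ring oxygen O1) are carried as three substituted carbons of a pyridazine, and C3a–C4 as a terminal alkyne held on the O1–C2–C3 tether.
2. Key disconnection: C3a–C7a and C4–C5, made together by intramolecular [4+2] cycloaddition of a 3-alkoxy-6-acetylpyridazine onto the alkyne and loss of N2. The dihydrofuran ring and the benzene ring both form in this one step; no ring of the target exists before it.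
3. The cycloaddition precursor comes from O1–C7a bond formation (SNAr of a syn-configured hexenynol on a 6-chloropyridazine Weinreb amide) and methyl ketone formation. The pyridazine comes from 4,6-dichloropyridazine-3-carboxylic acid and 4-methoxybenzyl alcohol.
4. C2 and C3 are set in an Evans syn-glycolate aldol reaction with methacrolein; the imide carbon becomes the alkyne (C3a–C4) by reduction and Ohira–Bestmann homologation.
5. End game: selective removal of the C3 3,4-dimethoxybenzyl ether, acylation with (Z)-2-(acetoxymethyl)but-2-enoic acid (from crotonaldehyde by α-iodination, reduction and carboxylation of the vinyllithium), and oxidative removal of the C6 4-methoxybenzyl ether.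

Key step: step 12

Remark: the C3 oxygen is carried as a 3,4-dimethoxybenzyl ether instead of a silyl ether, because a silyl group would migrate to the neighbouring alkoxide during the SNAr step, and the acetyl group is carried as a Weinreb amide (from 4,6-dichloropyridazine-3-carboxylic acid, taken as a purchasable building block) so that neither an enolisable ketone nor a zerovalent palladium catalyst meets the alkoxide or the allylic heteroaryl ether.

**Route**

Step 1
Reactants: 1 3,4-dimethoxybenzyl alcohol; 2 bromoacetic acid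
Product: 3 2-[(3,4-dimethoxybenzyl)oxy]acetic acid
Conditions: NaH (2.5 equiv), THF, 0 °C then reflux; aq. HCl work-up
Reagents that add atoms: none
Why: Williamson ether synthesis, in which the sodium alkoxide of 1 displaces bromide from sodium bromoacetate by SN2 reaction, the standard way to benzyloxyacetic acids.

Step 2
Reactants: 3 2-[(3,4-dimethoxybenzyl)oxy]acetic acid; 4 (R)-4-benzyl-1,3-oxazolidin-2-one
Product: 6 (R)-4-benzyl-3-{2-[(3,4-dimethoxybenzyl)oxy]acetyl}-1,3-oxazolidin-2-one, via pivalic mixed anhydride 5 (not isolated)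
Conditions: t-BuCOCl, Et3N, THF, −20 °C; then LiCl, 4, rt
Reagents that add atoms: none
Why: N-acylation of the oxazolidinone through the pivaloyl mixed anhydride with LiCl activation, attack taking place at the less hindered glycolyl carbonyl group.

Step 3
Reactants: 6 (R)-4-benzyl-3-{2-[(3,4-dimethoxybenzyl)oxy]acetyl}-1,3-oxazolidin-2-one; 7 methacrolein
Product: 9 (R)-4-benzyl-3-{(2R,3S)-2-[(3,4-dimethoxybenzyl)oxy]-3-hydroxy-4-methylpent-4-enoyl}-1,3-oxazolidin-2-one, via boron enolate 8 (not isolated)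
Conditions: Bu2BOTf, Et3N, CH2Cl2, −78 to 0 °C; 7, −78 to 0 °C; pH 7 buffer, MeOH, H2O2, 0 °C
Reagents that add atoms: none
Why: Evans syn-aldol reaction, in which the (Z)-boron enolate adds 1,2 to the enal through a closed Zimmerman–Traxler transition state on the face away from the benzyl group of the (R)-auxiliary, setting the 2R and 3S centres (later C3 and C2 of the benzofuran) in the syn relationship.

Step 4
Reactants: 9 (R)-4-benzyl-3-{(2R,3S)-2-[(3,4-dimethoxybenzyl)oxy]-3-hydroxy-4-methylpent-4-enoyl}-1,3-oxazolidin-2-one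
Product: 10 (2R,3S)-2-[(3,4-dimethoxybenzyl)oxy]-3-hydroxy-N-methoxy-N,4-dimethylpent-4-enamide
Conditions: Me3Al, MeNHOMe·HCl, CH2Cl2, −20 to 0 °C; aq. potassium sodium tartrate
Reagents that add atoms: N,O-dimethylhydroxylamine hydrochloride, CNOC.Cl
Why: Weinreb transamidation with the aluminium amide, which is assisted by the free β-hydroxyl group and should release the auxiliary without epimerisation.

Step 5
Reactants: 10 (2R,3S)-2-[(3,4-dimethoxybenzyl)oxy]-3-hydroxy-N-methoxy-N,4-dimethylpent-4-enamide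
Product: 11 (2R,3S)-2-[(3,4-dimethoxybenzyl)oxy]-N-methoxy-N,4-dimethyl-3-[(triethylsilyl)oxy]pent-4-enamide
Conditions: Et3SiCl, imidazole, DMF, 0 °C to rt
Reagents that add atoms: chlorotriethylsilane, CC[Si](Cl)(CC)CC
Why: Silylation of the secondary alcohol, needed because a free β-hydroxy aldehyde would undergo retro-aldol cleavage under the basic homologation that follows.

Step 6
Reactants: 11 (2R,3S)-2-[(3,4-dimethoxybenzyl)oxy]-N-methoxy-N,4-dimethyl-3-[(triethylsilyl)oxy]pent-4-enamide
Product: 13 triethyl({(3S,4S)-4-[(3,4-dimethoxybenzyl)oxy]-2-methylhex-1-en-5-yn-3-yl}oxy)silane, via aldehyde 12 (not isolated)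
Conditions: i-Bu2AlH, THF, −78 °C; then MeOH, K2CO3, dimethyl (1-diazo-2-oxopropyl)phosphonate, −78 °C to rt
Reagents that add atoms: dimethyl (1-diazo-2-oxopropyl)phosphonate, CC(=O)C(=[N+]=[N-])P(=O)(OC)OC
Why: Reduction of the Weinreb amide stops at the aldehyde through the chelated aluminium hemiaminal, and Ohira–Bestmann (Seyferth–Gilbert) homologation in the same flask converts it into the terminal alkyne under carbonate conditions mild enough to keep the α-alkoxy centre.

Step 7
Reactants: 13 triethyl({(3S,4S)-4-[(3,4-dimethoxybenzyl)oxy]-2-methylhex-1-en-5-yn-3-yl}oxy)silane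
Product: 14 (3S,4S)-4-[(3,4-dimethoxybenzyl)oxy]-2-methylhex-1-en-5-yn-3-ol
Conditions: PPTS (cat.), MeOH, rt
Reagents that add atoms: none
Why: Acid-catalysed methanolysis of the triethylsilyl ether, which should leave the benzyl-type ether, the alkene and the alkyne untouched.

Step 8
Reactants: 15 4,6-dichloropyridazine-3-carboxylic acid
Product: 17 4,6-dichloro-N-methoxy-N-methylpyridazine-3-carboxamide, via acid chloride 16 (not isolated)
Conditions: (COCl)2, DMF (cat.), CH2Cl2, 0 °C to rt; then MeNHOMe·HCl, i-Pr2NEt, CH2Cl2, −20 to 0 °C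
Reagents that add atoms: N,O-dimethylhydroxylamine hydrochloride, CNOC.Cl
Why: Acid chloride formation under Vilsmeier catalysis followed by amidation, N-acylation of the hydroxylamine being much faster at low temperature than substitution of the ring chlorides.

Step 9
Reactants: 17 4,6-dichloro-N-methoxy-N-methylpyridazine-3-carboxamide; 18 4-methoxybenzyl alcohol
Product: 19 6-chloro-N-methoxy-4-[(4-methoxybenzyl)oxy]-N-methylpyridazine-3-carboxamide
Conditions: 18 (1.0 equiv), NaH, THF, 0 °C; added to 17, THF, −40 to 0 °C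
Reagents that add atoms: none
Why: Nucleophilic aromatic substitution (SNAr) at C4, the most electrophilic position of the dichlorodiazine because it is para to N1 and ortho to the carboxamide, which also guides the sodium alkoxide, so that one equivalent at low temperature should give the 4-ether.

Step 10
Reactants: 14 (3S,4S)-4-[(3,4-dimethoxybenzyl)oxy]-2-methylhex-1-en-5-yn-3-ol; 19 6-chloro-N-methoxy-4-[(4-methoxybenzyl)oxy]-N-methylpyridazine-3-carboxamide
Product: 20 6-({(3S,4S)-4-[(3,4-dimethoxybenzyl)oxy]-2-methylhex-1-en-5-yn-3-yl}oxy)-N-methoxy-4-[(4-methoxybenzyl)oxy]-N-methylpyridazine-3-carboxamide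
Conditions: 14, NaH, THF, 0 °C; then 19, 0 °C to rt
Reagents that add atoms: none
Why: Nucleophilic aromatic substitution (SNAr) of the remaining chloride at C6, which is next to N1 and para to the carboxamide-bearing carbon, while the benzyl-type group on the neighbouring oxygen of 14 cannot migrate to the alkoxide and the amide cannot be enolised.

Step 11
Reactants: 20 6-({(3S,4S)-4-[(3,4-dimethoxybenzyl)oxy]-2-methylhex-1-en-5-yn-3-yl}oxy)-N-methoxy-4-[(4-methoxybenzyl)oxy]-N-methylpyridazine-3-carboxamide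
Product: 21 1-[6-({(3S,4S)-4-[(3,4-dimethoxybenzyl)oxy]-2-methylhex-1-en-5-yn-3-yl}oxy)-4-[(4-methoxybenzyl)oxy]pyridazin-3-yl]ethan-1-one
Conditions: MeMgBr (3 equiv), THF, −78 to 0 °C; aq. NH4Cl
Reagents that add atoms: methylmagnesium bromide, C[Mg]Br
Why: Weinreb ketone synthesis, in which the Grignard reagent adds only once because the chelated tetrahedral magnesium adduct survives until work-up, the alkyne C–H merely consuming one further equivalent.

Step 12
Reactants: 21 1-[6-({(3S,4S)-4-[(3,4-dimethoxybenzyl)oxy]-2-methylhex-1-en-5-yn-3-yl}oxy)-4-[(4-methoxybenzyl)oxy]pyridazin-3-yl]ethan-1-one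
Product: 23 1-{(2S,3S)-3-[(3,4-dimethoxybenzyl)oxy]-6-[(4-methoxybenzyl)oxy]-2-(prop-1-en-2-yl)-2,3-dihydro-1-benzofuran-5-yl}ethan-1-one, via bridged azo cycloadduct 22 (not isolated)
Conditions: 1,2-dichlorobenzene (0.01 M, degassed), BHT (cat.), 180 °C, sealed vessel
Reagents that add atoms: none
Why: The acetyl-bearing 1,2-diazine acts as the electron-poor 4π component across its two carbons next to nitrogen and the tethered terminal alkyne as the 2π component, so that an intramolecular inverse-electron-demand Diels–Alder reaction forms C3a–C7a and C4–C5, and the bridged azo adduct then loses dinitrogen by retro-Diels–Alder reaction to give the benzene ring. The closest known reaction type is the thermal cyclisation of 3-(but-3-ynyloxy)pyridazines to 2,3-dihydrobenzofurans. The dihydrofuran ring closes through the three-atom O1–C2–C3 tether in the same [4+2] event as a five-membered ring fused at the new C3a–C7a bond, and the six-membered carbocycle closes as the cycloadduct and becomes aromatic on cycloreversion. No lasting stereocentre is made, since the two bridgehead carbons return to sp2, and C2 and C3 are carried unchanged from the acyclic ether. Regiochemistry is fixed by the tether, which can only deliver the internal alkyne carbon to the ether-bearing diazine carbon; the step needs the cycloaddition to outrun the [3,3] shift of the allylic group from the ether oxygen to the ring nitrogen, which the LUMO-lowering acetyl group, the two substituents on the tether and high dilution should secure.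

Step 13
Reactants: 23 1-{(2S,3S)-3-[(3,4-dimethoxybenzyl)oxy]-6-[(4-methoxybenzyl)oxy]-2-(prop-1-en-2-yl)-2,3-dihydro-1-benzofuran-5-yl}ethan-1-one
Product: 24 1-{(2S,3S)-3-hydroxy-6-[(4-methoxybenzyl)oxy]-2-(prop-1-en-2-yl)-2,3-dihydro-1-benzofuran-5-yl}ethan-1-one
Conditions: DDQ (1.2 equiv), CH2Cl2/pH 7 phosphate buffer (10:1), 0 °C
Reagents that add atoms: none
Why: Oxidative benzyl ether cleavage with DDQ, in which the more electron-rich 3,4-dimethoxybenzyl ether should be oxidised well before the 4-methoxybenzyl ether of the acetyl-deactivated phenol, so that the C3 hydroxyl alone is freed under buffered conditions that do not ionise the benzylic C3–O bond.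

Step 14
Reactants: 25 (E)-but-2-enal (crotonaldehyde)
Product: 26 (Z)-2-iodobut-2-enal
Conditions: I2, K2CO3, DMAP (cat.), THF/H2O, rt
Reagents that add atoms: iodine, II
Why: α-Iodination of the enal by nucleophilic catalysis (Baylis–Hillman-type addition of DMAP, iodination of the enolate, elimination), which gives the isomer with iodine and methyl cis.

Step 15
Reactants: 26 (Z)-2-iodobut-2-enal
Product: 27 (Z)-2-iodobut-2-en-1-ol
Conditions: NaBH4, MeOH, 0 °C
Reagents that add atoms: none
Why: 1,2-Reduction of the aldehyde with borohydride, the vinyl iodide and the alkene geometry being unaffected.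

Step 16
Reactants: 27 (Z)-2-iodobut-2-en-1-ol
Product: 29 (Z)-2-(hydroxymethyl)but-2-enoic acid, via dilithio alkoxide 28 (not isolated)
Conditions: t-BuLi (3.1 equiv), Et2O, −78 °C; CO2; aq. HCl
Reagents that add atoms: carbon dioxide, O=C=O
Why: Iodine–lithium exchange on the lithium alkoxide proceeds with retention of alkene geometry, and carboxylation of the vinyllithium places the carboxyl group cis to the methyl group.

Step 17
Reactants: 29 (Z)-2-(hydroxymethyl)but-2-enoic acid
Product: 30 (Z)-2-(acetoxymethyl)but-2-enoic acid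
Conditions: Ac2O, pyridine, CH2Cl2, 0 °C to rt; aqueous work-up
Reagents that add atoms: acetic anhydride, CC(=O)OC(C)=O
Why: O-Acetylation of the primary allylic alcohol, any mixed anhydride formed at the carboxyl group being hydrolysed on aqueous work-up.

Step 18
Reactants: 24 1-{(2S,3S)-3-hydroxy-6-[(4-methoxybenzyl)oxy]-2-(prop-1-en-2-yl)-2,3-dihydro-1-benzofuran-5-yl}ethan-1-one; 30 (Z)-2-(acetoxymethyl)but-2-enoic acid
Product: 32 (2S,3S)-5-acetyl-6-[(4-methoxybenzyl)oxy]-2-(prop-1-en-2-yl)-2,3-dihydro-1-benzofuran-3-yl (2Z)-2-(acetoxymethyl)but-2-enoate, via trichlorobenzoic mixed anhydride 31 (not isolated)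
Conditions: 30 (2 equiv), 2,4,6-trichlorobenzoyl chloride, Et3N, toluene, rt; then 24, toluene, 80 °C
Reagents that add atoms: none
Why: Yamaguchi-type esterification through the mixed trichlorobenzoic anhydride run without a nucleophilic catalyst, the protocol established for angelate esters, so that neither conjugate addition (Z to E isomerisation) nor SN2′ displacement of the allylic acetate is opened and C3 keeps its configuration because its C–O bond is not broken.

Step 19
Reactants: 32 (2S,3S)-5-acetyl-6-[(4-methoxybenzyl)oxy]-2-(prop-1-en-2-yl)-2,3-dihydro-1-benzofuran-3-yl (2Z)-2-(acetoxymethyl)but-2-enoate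
Product: 33 (2S,3S)-5-acetyl-6-hydroxy-2-(prop-1-en-2-yl)-2,3-dihydro-1-benzofuran-3-yl (2Z)-2-(acetoxymethyl)but-2-enoate (CNP0193314.1)
Conditions: DDQ (2–3 equiv), CH2Cl2/pH 7 phosphate buffer (10:1), rt
Reagents that add atoms: none
Why: Oxidative cleavage of the 4-methoxybenzyl aryl ether with DDQ under buffered conditions that are neither acidic nor basic, which should spare the ionisable C3 ester, the allylic acetate and both alkenes.

**Compound list**

1 | 3,4-dimethoxybenzyl alcohol | COc1ccc(CO)cc1OC | starting material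
2 | bromoacetic acid | OC(=O)CBr | starting material
3 | 2-[(3,4-dimethoxybenzyl)oxy]acetic acid | COc1ccc(COCC(=O)O)cc1OC | intermediate
4 | (R)-4-benzyl-1,3-oxazolidin-2-one | O=C1N[C@H](Cc2ccccc2)CO1 | starting material
5 | mixed anhydride of 3 with pivalic acid (formed in the flask) | COc1ccc(COCC(=O)OC(=O)C(C)(C)C)cc1OC | intermediate
6 | (R)-4-benzyl-3-{2-[(3,4-dimethoxybenzyl)oxy]acetyl}-1,3-oxazolidin-2-one | COc1ccc(COCC(=O)N2[C@H](Cc3ccccc3)COC2=O)cc1OC | intermediate
7 | methacrolein | C=C(C)C=O | starting material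
8 | (Z)-dibutylboron enolate of 6 (formed in the flask) | CCCCB(CCCC)O/C(=C\OCc1ccc(OC)c(OC)c1)N1[C@H](Cc2ccccc2)COC1=O | intermediate
9 | (R)-4-benzyl-3-{(2R,3S)-2-[(3,4-dimethoxybenzyl)oxy]-3-hydroxy-4-methylpent-4-enoyl}-1,3-oxazolidin-2-one | C=C(C)[C@H](O)[C@@H](OCc1ccc(OC)c(OC)c1)C(=O)N1[C@H](Cc2ccccc2)COC1=O | intermediate
10 | (2R,3S)-2-[(3,4-dimethoxybenzyl)oxy]-3-hydroxy-N-methoxy-N,4-dimethylpent-4-enamide | C=C(C)[C@H](O)[C@@H](OCc1ccc(OC)c(OC)c1)C(=O)N(C)OC | intermediate
11 | (2R,3S)-2-[(3,4-dimethoxybenzyl)oxy]-N-methoxy-N,4-dimethyl-3-[(triethylsilyl)oxy]pent-4-enamide | C=C(C)[C@H](O[Si](CC)(CC)CC)[C@@H](OCc1ccc(OC)c(OC)c1)C(=O)N(C)OC | intermediate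
12 | (2R,3S)-2-[(3,4-dimethoxybenzyl)oxy]-4-methyl-3-[(triethylsilyl)oxy]pent-4-enal (formed in the flask) | C=C(C)[C@H](O[Si](CC)(CC)CC)[C@@H](OCc1ccc(OC)c(OC)c1)C=O | intermediate
13 | triethyl({(3S,4S)-4-[(3,4-dimethoxybenzyl)oxy]-2-methylhex-1-en-5-yn-3-yl}oxy)silane | C=C(C)[C@H](O[Si](CC)(CC)CC)[C@@H](OCc1ccc(OC)c(OC)c1)C#C | intermediate
14 | (3S,4S)-4-[(3,4-dimethoxybenzyl)oxy]-2-methylhex-1-en-5-yn-3-ol | C=C(C)[C@H](O)[C@@H](OCc1ccc(OC)c(OC)c1)C#C | intermediate
15 | 4,6-dichloropyridazine-3-carboxylic acid | OC(=O)c1nnc(Cl)cc1Cl | starting material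
16 | 4,6-dichloropyridazine-3-carbonyl chloride (formed in the flask) | O=C(Cl)c1nnc(Cl)cc1Cl | intermediate
17 | 4,6-dichloro-N-methoxy-N-methylpyridazine-3-carboxamide | CON(C)C(=O)c1nnc(Cl)cc1Cl | intermediate
18 | 4-methoxybenzyl alcohol | COc1ccc(CO)cc1 | starting material
19 | 6-chloro-N-methoxy-4-[(4-methoxybenzyl)oxy]-N-methylpyridazine-3-carboxamide | CON(C)C(=O)c1nnc(Cl)cc1OCc1ccc(OC)cc1 | intermediate
20 | 6-({(3S,4S)-4-[(3,4-dimethoxybenzyl)oxy]-2-methylhex-1-en-5-yn-3-yl}oxy)-N-methoxy-4-[(4-methoxybenzyl)oxy]-N-methylpyridazine-3-carboxamide | C=C(C)[C@@H]([C@@H](OCc1ccc(OC)c(OC)c1)C#C)Oc1cc(OCc2ccc(OC)cc2)c(C(=O)N(C)OC)nn1 | intermediate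
21 | 1-[6-({(3S,4S)-4-[(3,4-dimethoxybenzyl)oxy]-2-methylhex-1-en-5-yn-3-yl}oxy)-4-[(4-methoxybenzyl)oxy]pyridazin-3-yl]ethan-1-one (cycloaddition precursor) | C=C(C)[C@@H]([C@@H](OCc1ccc(OC)c(OC)c1)C#C)Oc1cc(OCc2ccc(OC)cc2)c(C(C)=O)nn1 | intermediate
22 | bridged azo cycloadduct of 21, a 2,3-diazabicyclo[2.2.2]octa-2,5,7-triene fused to the dihydrofuran ring (formed in the flask, bridgehead configuration not defined) | CC(=O)C12N=NC3(O[C@@H](C(C)=C)[C@@H](OCc4ccc(OC)c(OC)c4)C3=C1)C=C2OCc1ccc(OC)cc1 | intermediate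
23 | 1-{(2S,3S)-3-[(3,4-dimethoxybenzyl)oxy]-6-[(4-methoxybenzyl)oxy]-2-(prop-1-en-2-yl)-2,3-dihydro-1-benzofuran-5-yl}ethan-1-one (cis) | C=C(C)[C@@H]1Oc2cc(OCc3ccc(OC)cc3)c(C(C)=O)cc2[C@@H]1OCc1ccc(OC)c(OC)c1 | intermediate
24 | 1-{(2S,3S)-3-hydroxy-6-[(4-methoxybenzyl)oxy]-2-(prop-1-en-2-yl)-2,3-dihydro-1-benzofuran-5-yl}ethan-1-one (cis) | C=C(C)[C@@H]1Oc2cc(OCc3ccc(OC)cc3)c(C(C)=O)cc2[C@@H]1O | intermediate
25 | (E)-but-2-enal (crotonaldehyde) | C/C=C/C=O | starting material
26 | (Z)-2-iodobut-2-enal | C/C=C(\I)C=O | intermediate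
27 | (Z)-2-iodobut-2-en-1-ol | C/C=C(\I)CO | intermediate
28 | lithium (E)-2-lithiobut-2-en-1-olate (formed in the flask) | C/C=C(\[Li])CO[Li] | intermediate
29 | (Z)-2-(hydroxymethyl)but-2-enoic acid | C/C=C(\C(=O)O)CO | intermediate
30 | (Z)-2-(acetoxymethyl)but-2-enoic acid | C/C=C(\C(=O)O)COC(C)=O | intermediate
31 | mixed anhydride of 30 with 2,4,6-trichlorobenzoic acid (formed in the flask) | C/C=C(\C(=O)OC(=O)c1c(Cl)cc(Cl)cc1Cl)COC(C)=O | intermediate
32 | (2S,3S)-5-acetyl-6-[(4-methoxybenzyl)oxy]-2-(prop-1-en-2-yl)-2,3-dihydro-1-benzofuran-3-yl (2Z)-2-(acetoxymethyl)but-2-enoate | C=C(C)[C@@H]1Oc2cc(OCc3ccc(OC)cc3)c(C(C)=O)cc2[C@@H]1OC(=O)/C(=C\C)COC(C)=O | intermediate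
33 | (2S,3S)-5-acetyl-6-hydroxy-2-(prop-1-en-2-yl)-2,3-dihydro-1-benzofuran-3-yl (2Z)-2-(acetoxymethyl)but-2-enoate (CNP0193314.1) | C=C(C)[C@@H]1Oc2cc(O)c(C(C)=O)cc2[C@@H]1OC(=O)/C(=C\C)COC(C)=O | target

**Step count and risks**

Total step count: 19. Longest linear sequence: 13 steps (steps 1–7, 10–13, 18 and 19).

Steps most likely to fail:

Step 12. The allylic group may shift from the ether oxygen to the neighbouring ring nitrogen by a [3,3] process, or the benzyl-type ethers may be lost thermally, faster than the cycloaddition takes place. The fallback sets out from 21 and comes back to the route at 23. The isopropenyl group of 21 would first be hydrated (Co(acac)2, PhSiH3, O2, i-PrOH; Mukaiyama hydration, the terminal alkyne reacting more slowly) to the tertiary alcohol 1-[6-({(3R,4S)-4-[(3,4-dimethoxybenzyl)oxy]-2-hydroxy-2-methylhex-5-yn-3-yl}oxy)-4-[(4-methoxybenzyl)oxy]pyridazin-3-yl]ethan-1-one F1. F1 no longer holds an allylic ether and can be heated harder (1,2-dichlorobenzene, 200–220 °C). Cycloaddition through the bridged azo cycloadduct F2 and loss of dinitrogen should then give the 2-(2-hydroxypropan-2-yl)dihydrobenzofuran F3. Dehydration of F3 (SOCl2, pyridine, 0 °C; E2 removal of a methyl hydrogen from the chlorosulfite) would restore the isopropenyl group and give 23.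

Step 18. Acylation of the hindered cis C3 hydroxyl may be so slow that SN2′ displacement of the allylic acetate in the activated acid, or ionisation of the benzylic C3–O bond on long heating, takes over. The fallback sets out from 29 and 24 and comes back to the route at 32. Acid 29 would be silylated on both oxygens (t-BuMe2SiCl, imidazole, DMF) to the silyl ester silyl ether F4, and the silyl ester cleaved (K2CO3, MeOH/H2O, 0 °C) to (2Z)-2-{[(tert-butyldimethylsilyl)oxy]methyl}but-2-enoic acid F5. With no allylic leaving group present, its mixed anhydride with 2,4,6-trichlorobenzoic acid F6 can be used in larger excess and for longer at 80–100 °C against 24, to give the silyloxymethyl ester F7. Buffered desilylation (Bu4NF, AcOH, THF) should give the hydroxymethyl ester F8, and acetylation of its primary allylic alcohol (Ac2O, pyridine, 0 °C) would give 32.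

Step 19. Oxidation of the 4-methoxybenzyl ether of an acetyl-deactivated phenol may be sluggish, so that long exposure to DDQ degrades the ester. The fallback sets out from 24 and comes back to the route at 33. The aryl ether would be cleaved before the ester is made, by chelation-assisted Lewis acid cleavage (MgBr2·OEt2, CH2Cl2/Et2O; the acetyl oxygen and the ether oxygen bind magnesium and bromide removes the benzyl group), to 1-[(2S,3S)-3,6-dihydroxy-2-(prop-1-en-2-yl)-2,3-dihydro-1-benzofuran-5-yl]ethan-1-one F9. The phenol alone would be silylated (i-Pr3SiCl, imidazole, DMF; the hindered secondary C3 hydroxyl should not react) to the aryl triisopropylsilyl ether F10. F10 would be acylated with mixed anhydride 31 as in step 18 to the silyl-protected ester F11, and the aryl silyl ether removed with buffered fluoride (Bu4NF, AcOH, THF, 0 °C) to give 33.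

**Further compounds**

F1 | step 12 | 1-[6-({(3R,4S)-4-[(3,4-dimethoxybenzyl)oxy]-2-hydroxy-2-methylhex-5-yn-3-yl}oxy)-4-[(4-methoxybenzyl)oxy]pyridazin-3-yl]ethan-1-one | CC(C)(O)[C@@H]([C@@H](OCc1ccc(OC)c(OC)c1)C#C)Oc1cc(OCc2ccc(OC)cc2)c(C(C)=O)nn1
F2 | step 12 | bridged azo cycloadduct of F1 (bridgehead configuration not defined) | CC(=O)C12N=NC3(O[C@@H](C(C)(C)O)[C@@H](OCc4ccc(OC)c(OC)c4)C3=C1)C=C2OCc1ccc(OC)cc1
F3 | step 12 | 1-{(2R,3S)-3-[(3,4-dimethoxybenzyl)oxy]-2-(2-hydroxypropan-2-yl)-6-[(4-methoxybenzyl)oxy]-2,3-dihydro-1-benzofuran-5-yl}ethan-1-one | CC(C)(O)[C@@H]1Oc2cc(OCc3ccc(OC)cc3)c(C(C)=O)cc2[C@@H]1OCc1ccc(OC)c(OC)c1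
F4 | step 18 | tert-butyldimethylsilyl (2Z)-2-{[(tert-butyldimethylsilyl)oxy]methyl}but-2-enoate | C/C=C(\C(=O)O[Si](C)(C)C(C)(C)C)CO[Si](C)(C)C(C)(C)C
F5 | step 18 | (2Z)-2-{[(tert-butyldimethylsilyl)oxy]methyl}but-2-enoic acid | C/C=C(\C(=O)O)CO[Si](C)(C)C(C)(C)C
F6 | step 18 | mixed anhydride of F5 with 2,4,6-trichlorobenzoic acid | C/C=C(\C(=O)OC(=O)c1c(Cl)cc(Cl)cc1Cl)CO[Si](C)(C)C(C)(C)C
F7 | step 18 | (2S,3S)-5-acetyl-6-[(4-methoxybenzyl)oxy]-2-(prop-1-en-2-yl)-2,3-dihydro-1-benzofuran-3-yl (2Z)-2-{[(tert-butyldimethylsilyl)oxy]methyl}but-2-enoate | C=C(C)[C@@H]1Oc2cc(OCc3ccc(OC)cc3)c(C(C)=O)cc2[C@@H]1OC(=O)/C(=C\C)CO[Si](C)(C)C(C)(C)C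
F8 | step 18 | (2S,3S)-5-acetyl-6-[(4-methoxybenzyl)oxy]-2-(prop-1-en-2-yl)-2,3-dihydro-1-benzofuran-3-yl (2Z)-2-(hydroxymethyl)but-2-enoate | C=C(C)[C@@H]1Oc2cc(OCc3ccc(OC)cc3)c(C(C)=O)cc2[C@@H]1OC(=O)/C(=C\C)CO
F9 | step 19 | 1-[(2S,3S)-3,6-dihydroxy-2-(prop-1-en-2-yl)-2,3-dihydro-1-benzofuran-5-yl]ethan-1-one | C=C(C)[C@@H]1Oc2cc(O)c(C(C)=O)cc2[C@@H]1O
F10 | step 19 | 1-{(2S,3S)-3-hydroxy-2-(prop-1-en-2-yl)-6-[(triisopropylsilyl)oxy]-2,3-dihydro-1-benzofuran-5-yl}ethan-1-one | C=C(C)[C@@H]1Oc2cc(O[Si](C(C)C)(C(C)C)C(C)C)c(C(C)=O)cc2[C@@H]1O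
F11 | step 19 | (2S,3S)-5-acetyl-2-(prop-1-en-2-yl)-6-[(triisopropylsilyl)oxy]-2,3-dihydro-1-benzofuran-3-yl (2Z)-2-(acetoxymethyl)but-2-enoate | C=C(C)[C@@H]1Oc2cc(O[Si](C(C)C)(C(C)C)C(C)C)c(C(C)=O)cc2[C@@H]1OC(=O)/C(=C\C)COC(C)=O
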